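The route rests on disconnecting the O1–C2 bond of the 2H-pyran ring. C2 is a fully substituted allylic carbon between the C3=C4 alkene and the ring oxygen, so a C2 carbinol ionises to an allyl cation delocalised from C2 through C3 to C4 and into the C8a-oxygenated benzene ring, and both carbinol enantiomers give this one planar species. A chiral Brønsted acid then lets the C8a oxygen close onto C2, making the pyran ring and the C2 stereocentre in one operation. The precursor is the racemic (E)-o-hydroxystyryl tertiary alcohol obtained by Heck coupling of racemic geranyllinalool with a 6-O-silylated iodomethylhydroquinone.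

Key step: step 4

Assumption: geranyllinalool is bought as the (6E,10E) isomer, racemic at C3; the C3 configuration is irrelevant because step 4 erases it.
Assumption: the (R)-configured catalyst is taken to deliver the (S)-chromene; the sense of induction is to be checked on the first run and the (S)-catalyst used in the same way if it is opposite.

Step 1
Reactants: 1 methylhydroquinone
Product: 2 4-[(tert-butyldimethylsilyl)oxy]-2-methylphenol
Conditions: TBSCl (1.0 equiv), imidazole (2 equiv), DMF, −20 → 0 °C
Reagents that add atoms: tert-butyldimethylsilyl chloride, CC(C)(C)[Si](C)(C)Cl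
Why: Silyl ether formation with TBSCl/imidazole is governed by sterics, so the 4-hydroxyl with two ortho hydrogens should react ahead of the 1-hydroxyl next to the methyl group, and a slight deficit of silyl chloride at low temperature should keep double silylation small.

Step 2
Reactants: 2 4-[(tert-butyldimethylsilyl)oxy]-2-methylphenol
Product: 3 4-[(tert-butyldimethylsilyl)oxy]-2-iodo-6-methylphenol
Conditions: I2 (1.05 equiv), morpholine (2.2 equiv), CH2Cl2, 0 °C → rt; aq. Na2S2O3 wash
Reagents that add atoms: iodine, II
Why: Electrophilic aromatic iodination by the iodine–morpholine complex is directed ortho/para by the free hydroxyl, whose para position and one ortho position are blocked, so iodine should enter only at C6 next to the hydroxyl while the mildly basic medium spares the silyl ether.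

Step 3
Reactants: 3 4-[(tert-butyldimethylsilyl)oxy]-2-iodo-6-methylphenol; 4 racemic (6E,10E)-geranyllinalool (1.3 equiv)
Product: 5 racemic 2-[(1E,6E,10E)-3-hydroxy-3,7,11,15-tetramethylhexadeca-1,6,10,14-tetraenyl]-4-[(tert-butyldimethylsilyl)oxy]-6-methylphenol
Conditions: Pd(OAc)2 (5 mol%), P(o-tol)3 (10 mol%), Et3N (3 equiv), MeCN, 75 °C, Ar; chromatography on Et3N-deactivated silica, stored cold
Reagents that add atoms: none
Why: In this Mizoroki–Heck reaction the aryl–palladium species adds to the only monosubstituted alkene with the aryl group at the terminal carbon, and because the carbinol carbon carries no hydrogen, syn β-hydride elimination can only give the (E)-styrenyl tertiary alcohol, while the amine keeps the medium basic so that the acid-labile carbinol does not ionise.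

Step 4
Reactants: 5 racemic (E)-o-hydroxystyryl tertiary alcohol
Product: 7 (S)-6-O-TBS ether of the target chromene, via vinyl o-quinone methide 6 (not isolated)
Conditions: (R)-3,3'-bis(2,4,6-triisopropylphenyl)-BINOL N-triflylphosphoramide (5 mol%), toluene (0.02 M), −78 °C, dark; Et3N quench at −78 °C; Et3N-deactivated silica
Reagents that add atoms: none
Why: Proposed new method: the acid protonates the tertiary hydroxyl of either enantiomer of 5 and water leaves, giving one planar 1-aryl-3,3-dialkylallyl cation (C2–C3–C4, extended into the ring by the C8a hydroxyl) as a contact ion pair with the chiral phosphoramide anion, so the carbinol configuration is erased. Transfer of the C8a–OH proton to the anion gives the vinyl o-quinone methide 6, held to the catalyst by a hydrogen bond, and its C4=C4a geometry can turn over by reprotonation until C2 lies beside the carbonyl oxygen. The pyran ring then closes by oxa-6π electrocyclisation, which can equally be read as 6-endo addition of the C8a oxygen to the C2 end of the allyl system, and this forms the O1–C2 bond. The closest known reaction type is the chiral Brønsted acid-catalysed dehydrative intramolecular allylic substitution of o-hydroxycinnamyl tertiary alcohols bearing an aryl and an alkyl group on the carbinol carbon to 2,2-disubstituted 2H-chromenes, and the untested element here is a methyl/CH2R pair at C2. The C2 stereocentre is under catalyst control alone: the 3,3'-aryl walls of the binaphthyl anion must seat the methyl group and turn the long CH2 arm outward so that oxygen bonds to one face of C2. The step needs enantioface selectivity and O-closure ahead of cation capture by the C3'=C4' alkene, proton loss to dienes and re-ionisation of 7; the ortho hydroxyl (easy ionisation at −78 °C and an internal trap), the E alkene (no uncatalysed closure of 5) and the acid-stable, non-basic aryl silyl ether help, together with cold toluene and a cold amine quench.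

Step 5
Reactants: 7 (S)-6-O-TBS ether of the target chromene
Product: 8 (S)-2,8-dimethyl-2-[(3E,7E)-4,8,12-trimethyltrideca-3,7,11-trien-1-yl]-2H-chromen-6-ol (target)
Conditions: TBAF (1.2 equiv), AcOH (1.2 equiv), THF, 0 °C, Ar, dark
Reagents that add atoms: none
Why: Fluoride cleaves the aryl Si–O bond by forming the stronger Si–F bond (standard silyl ether deprotection), and the acetic acid buffer keeps the liberated phenol protonated yet is far too weak to ionise the C2–O1 bond, so the C2 stereocentre and the three chain alkenes should be untouched.

Compound list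
1 | methylhydroquinone (2-methylbenzene-1,4-diol) | Cc1cc(O)ccc1O | starting material
2 | 4-[(tert-butyldimethylsilyl)oxy]-2-methylphenol | Cc1cc(O[Si](C)(C)C(C)(C)C)ccc1O | intermediate
3 | 4-[(tert-butyldimethylsilyl)oxy]-2-iodo-6-methylphenol | Cc1cc(O[Si](C)(C)C(C)(C)C)cc(I)c1O | intermediate
4 | racemic (6E,10E)-geranyllinalool, (6E,10E)-3,7,11,15-tetramethylhexadeca-1,6,10,14-tetraen-3-ol | CC(C)=CCC/C(C)=C/CC/C(C)=C/CCC(C)(O)C=C | starting material
5 | racemic 2-[(1E,6E,10E)-3-hydroxy-3,7,11,15-tetramethylhexadeca-1,6,10,14-tetraenyl]-4-[(tert-butyldimethylsilyl)oxy]-6-methylphenol | CC(C)=CCC/C(C)=C/CC/C(C)=C/CCC(C)(O)/C=C/c1cc(O[Si](C)(C)C(C)(C)C)cc(C)c1O | intermediate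
6 | vinyl o-quinone methide: 4-[(tert-butyldimethylsilyl)oxy]-2-methyl-6-[(6E,10E)-3,7,11,15-tetramethylhexadeca-2,6,10,14-tetraen-1-ylidene]cyclohexa-2,4-dien-1-one, exocyclic C4=C4a bond Z (C3 syn to the carbonyl oxygen), C2=C3 geometry not fixed | CC(C)=CCC/C(C)=C/CC/C(C)=C/CCC(C)=C/C=C1/C=C(O[Si](C)(C)C(C)(C)C)C=C(C)C1=O | intermediate (not isolated)
7 | (S)-tert-butyldimethyl({2,8-dimethyl-2-[(3E,7E)-4,8,12-trimethyltrideca-3,7,11-trien-1-yl]-2H-chromen-6-yl}oxy)silane | CC(C)=CCC/C(C)=C/CC/C(C)=C/CC[C@@]1(C)C=Cc2cc(O[Si](C)(C)C(C)(C)C)cc(C)c2O1 | intermediate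
8 | (S)-2,8-dimethyl-2-[(3E,7E)-4,8,12-trimethyltrideca-3,7,11-trien-1-yl]-2H-chromen-6-ol | CC(C)=CCC/C(C)=C/CC/C(C)=C/CC[C@@]1(C)C=Cc2cc(O)cc(C)c2O1 | target

Total step count: 5. Longest linear sequence: 5 steps (1 → 2 → 3 → 5 → 7 → 8); geranyllinalool 4 enters at step 3.

Steps most likely to fail

1. Step 4 (Proposed new method). The ion pair may not tell methyl from the CH2 arm well enough, so enantioface selectivity may be poor. The cation may also be intercepted by the C3'=C4' alkene or lose a proton to dienes, and reversible C2–O1 ionisation may erode the enantiomeric purity before the quench. Fallback with known chemistry, setting out from 5: the ring is closed without stereocontrol by catalytic pyridinium p-toluenesulfonate in CH2Cl2 at room temperature, the classical acid-mediated dehydrative cyclisation of o-hydroxycinnamyl tertiary alcohols, to give the racemic 6-O-TBS chromene F1. The enantiomers are then separated by preparative chromatography on a polysaccharide chiral stationary phase; the (R)-enantiomer F2 is set aside and the (S)-enantiomer rejoins the route at 7.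

2. Step 3. Dehydrative ring closure or diene formation in the hot Heck mixture would give racemic chromene before the chiral catalyst is involved; the silyl ether may be lost, or oxidative addition of the electron-rich iodophenol may be slow. Fallback, setting out from 3: the styrenyl alcohol is assembled by a Suzuki–Miyaura coupling near room temperature. Purchased (5E,9E)-farnesylacetone F3 is treated with ethynylmagnesium bromide in THF at 0 °C to give the racemic propargylic alcohol F4. Copper-catalysed anti-Markovnikov protoboration (CuCl, Xantphos, NaOtBu, B2pin2, MeOH, THF, rt) converts it into the (E)-alkenyl pinacol boronate F5. Coupling of this boronate with 3 (Pd(dppf)Cl2, aq. K3PO4, THF, 40 °C) should give 5, where the route is rejoined.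

3. Step 1. Site discrimination between the two hydroxyls may be insufficient, or double silylation may dominate. Fallback, setting out from 1: both hydroxyls are acetylated (Ac2O, pyridine) to 2-methyl-1,4-phenylene diacetate F6. Lipase-catalysed butanolysis (n-BuOH, MTBE, rt) removes the unhindered acetate and should give 4-hydroxy-2-methylphenyl acetate F7. Silylation (TBSCl, imidazole) gives 4-[(tert-butyldimethylsilyl)oxy]-2-methylphenyl acetate F8. Aminolysis of the remaining acetate with pyrrolidine in THF at 0 °C should return the route at 2.

Further compounds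
F1 | step 4 | racemic tert-butyldimethyl({2,8-dimethyl-2-[(3E,7E)-4,8,12-trimethyltrideca-3,7,11-trien-1-yl]-2H-chromen-6-yl}oxy)silane | CC(C)=CCC/C(C)=C/CC/C(C)=C/CCC1(C)C=Cc2cc(O[Si](C)(C)C(C)(C)C)cc(C)c2O1
F2 | step 4 | (R)-enantiomer of 7 | CC(C)=CCC/C(C)=C/CC/C(C)=C/CC[C@]1(C)C=Cc2cc(O[Si](C)(C)C(C)(C)C)cc(C)c2O1
F3 | step 3 | (5E,9E)-farnesylacetone, (5E,9E)-6,10,14-trimethylpentadeca-5,9,13-trien-2-one (purchased, not made) | CC(C)=CCC/C(C)=C/CC/C(C)=C/CCC(C)=O
F4 | step 3 | racemic (6E,10E)-3,7,11,15-tetramethylhexadeca-6,10,14-trien-1-yn-3-ol | CC(C)=CCC/C(C)=C/CC/C(C)=C/CCC(C)(O)C#C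
F5 | step 3 | racemic (1E,6E,10E)-3,7,11,15-tetramethyl-1-(4,4,5,5-tetramethyl-1,3,2-dioxaborolan-2-yl)hexadeca-1,6,10,14-tetraen-3-ol | CC(C)=CCC/C(C)=C/CC/C(C)=C/CCC(C)(O)/C=C/B1OC(C)(C)C(C)(C)O1
F6 | step 1 | 2-methyl-1,4-phenylene diacetate | CC(=O)Oc1ccc(OC(C)=O)c(C)c1
F7 | step 1 | 4-hydroxy-2-methylphenyl acetate | CC(=O)Oc1ccc(O)cc1C
F8 | step 1 | 4-[(tert-butyldimethylsilyl)oxy]-2-methylphenyl acetate | CC(=O)Oc1ccc(O[Si](C)(C)C(C)(C)C)cc1C
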